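Count the lifetimes of the rate in the alder flask: elm has alder's charge, so its curve continues alder's.

| setting | alder | ash | larch | cedar | elm |
|---|---|---|---|---|---|
| substrate | 100 mM | 50.0 mM | 300 mM | 100 mM | 100 mM |
| coupling partner | 200 mM | 150 mM | 200 mM | 100 mM | 200 mM |
| time |  |  |  |  | 300 min |

| run | time / min | [target] / mM |
|---|---|---|
| alder run | 4.3 | 3.8 |
| alder run | 13 | 10.2 |
| alder run | 25 | 15.9 |
| alder run | 40 | 23.2 |
| alder run | 57 | 28.6 |
| alder run | 76 | 33.1 |
| alder run | 97 | 37.1 |
| alder run | 120 | 38.9 |
| ash run | 4.3 | 1.7 |
| ash run | 13 | 3.7 |
| ash run | 25 | 5.1 |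
| ash run | 40 | 9.0 |
| ash run | 57 | 10.5 |
| ash run | 76 | 12.8 |
| ash run | 97 | 14.1 |
| ash run | 120 | 17.0 |
| larch run | 4.3 | 9.8 |
| larch run | 13 | 26.7 |
| larch run | 25 | 44.8 |
| larch run | 40 | 60.9 |
| larch run | 57 | 72.8 |
| larch run | 76 | 79.8 |
| larch run | 97 | 85.0 |
| larch run | 120 | 87.3 |
| cedar run | 4.3 | 1.7 |
| cedar run | 13 | 3.9 |
| cedar run | 25 | 7.9 |
| cedar run | 40 | 11.8 |
| cedar run | 57 | 15.2 |
| cedar run | 76 | 16.9 |
| cedar run | 97 | 18.5 |
| cedar run | 120 | 20.1 |

(scatter of a reading: 0.5 mM)

1. apparent order in [substrate] of the starting rate, round the charge of the alder run (the rate where two percent of its substrate have turned into target) (one fixed amount of target, the same in the runs compared)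
2. apparent order in [coupling partner] of the starting rate, round the charge of the alder run (the rate where two percent of its substrate have turned into target)
3. target in the elm run at 300 min, as a share of the substrate charged

- Overall: substrate + coupling partner -> target.
- Constant volume, constant temperature.
- A reading of a species includes what of it is bound.
- "The second partner" is coupling partner.
- An order is taken over about fifteen percent of the charge, up and down.

1. Target at 25 min in larch over alder, and in alder over cedar, gives orders near 0.943 in c(substrate) and 1.01 in c(coupling partner). These are wide-span readings, not the local orders asked, but they point to a rate close to first order in each.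

2. First extreme: nothing is lost. The alder reading at 13 min gives a start rate of 0.785 mM min⁻¹. Substrate, the limiting reagent, then has a lifetime of 127 min at the charged c(coupling partner). A rate proportional to both concentrations carries elm to 81.8 % at 300 min. It also puts 54.6 mM in alder at 120 min, more than the 38.9 mM read there.

3. Second extreme: the rate dies on its own clock. Alder's rate falls from 0.543 mM min⁻¹ between 4.3 min and 40 min to 0.132 mM min⁻¹ between 76 min and 120 min. The rate lifetime, the time in which the rate falls by a factor e, reads 53.5 min.

4. From 97 min, the middle of the late stretch, to 300 min lie 3.79 rate lifetimes, so hardly any of the late rate remains. Still to come is the late rate times the lifetime, 7.06 mM, on top of 37.1 mM: 44.2 mM, or 44.2 % of the substrate charged.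

5. The first extreme is set aside, since alder already falls 15.7 mM short of it, and the second is taken as the estimate. The reckoning here commits to 44.2 %.

6. The forecast, a different number on different grounds, gave 0.97, 1.1 and 42 %, holding that the flattening “points to a reversible reaction”.

7. The flask gives orders of 1.0 and 1.1, and 32.9 % in elm.

    2 coupling partner ⇌ reagent dimer, settled at all times (62.90 L mol⁻¹)
    substrate + reagent dimer → target + coupling partner (0.09960 L mol⁻¹ min⁻¹)
    coupling partner → lost reagent (0.01146 min⁻¹)
    target → decomposed product (0.003654 min⁻¹)

That is 32.9 mM of target at 300 min, less than the 38.9 mM read at 120 min in alder with the same charge, and 11 percentage points below the reckoning. The equations hold a step from target to decomposed product, with a lifetime of 274 min. So 300 min in elm is 5.61 rate lifetimes but 1.10 target lifetimes.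

(The numbers in the tables are simulated with constants of no real substance; the scatter is artificial.)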